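**Strategy.** Ring B (C1′–C6′) is a resorcinol with OMe at C2′, free OH at C4′, a prenyl group at C5′ and the chroman at C1′, which is the pattern that a vinylketene and methoxyacetylene assemble. The route therefore cuts ring B back to a (3R,4R)-chroman-3-yl diazo dienone. One irradiation–heating operation (Wolff shift, [2+2] addition, four-electron opening, six-electron closure) forms four ring-B bonds and delivers the two oxygens already differentiated. The precursor is the cis-4,5-bis(silyloxy)chroman whose C3 carries C(=N2)–CO–CH=CH–CH2–CH=CMe2. Its two stereocentres come from an asymmetric Stetter cyclisation and a cis-selective ketone reduction.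

Key step: step 13

Remark on numbering: chroman atoms are O1, C2, C3, C4, C4a, C5–C8, C8a; ring B atoms are C1′–C6′; TBS = tert-butyldimethylsilyl.
Assumption: the (5aS,10bR) triazolium salt is taken to give (R)-7; if the sense of induction is the reverse, the equally available (5aR,10bS) antipode is used.
Assumption: catalyst-bound species of step 4 carry no number; sp3 centres that arise and vanish in the same flask (21, 24, 31, 33) and the alkene geometry of 27 are left unspecified.

**Route**

Step 1
Reactants: 1 2,4,6-trimethoxybenzaldehyde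
Product: 2 2,6-dihydroxy-4-methoxybenzaldehyde
Conditions: AlCl3 (3 equiv), CH2Cl2, 0 to 23 °C; cold dilute HCl
Reagents that add atoms: none
Why: Chelation-directed Lewis acid demethylation: AlCl3 held by the aldehyde oxygen cleaves only the two flanking aryl methyl ethers, so the C4 methoxy group, which has no carbonyl neighbour, should survive.

Step 2
Reactants: 2 2,6-dihydroxy-4-methoxybenzaldehyde; 3 methyl (2E)-4-bromobut-2-enoate
Product: 4 methyl (2E)-4-(2-formyl-3-hydroxy-5-methoxyphenoxy)but-2-enoate
Conditions: 3 (1.0 equiv), K2CO3 (1.0 equiv), acetone, 23 °C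
Reagents that add atoms: methyl (2E)-4-bromobut-2-enoate, COC(=O)/C=C/CBr
Why: Williamson etherification under limiting base: one phenoxide displaces the primary allylic bromide (SN2), after which the remaining hydroxyl is tied up in a hydrogen bond to the aldehyde and should resist a second alkylation.

Step 3
Reactants: 4 methyl (2E)-4-(2-formyl-3-hydroxy-5-methoxyphenoxy)but-2-enoate; 5 tert-butyldimethylsilyl chloride
Product: 6 methyl (2E)-4-[3-(tert-butyldimethylsilyloxy)-2-formyl-5-methoxyphenoxy]but-2-enoate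
Conditions: 5, imidazole, DMF, 23 °C
Reagents that add atoms: tert-butyldimethylsilyl chloride, CC(C)(C)[Si](C)(C)Cl
Why: Standard imidazole-mediated silylation of a phenol; doing it after the alkylation keeps the aryl silyl ether away from carbonate and phenoxide, and it removes the acidic OH that would quench the carbene catalyst of step 4.

Step 4
Reactants: 6 methyl (2E)-4-[3-(tert-butyldimethylsilyloxy)-2-formyl-5-methoxyphenoxy]but-2-enoate
Product: 7 methyl 2-[(3R)-5-(tert-butyldimethylsilyloxy)-7-methoxy-4-oxochroman-3-yl]acetate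
Conditions: (5aS,10bR)-2-(pentafluorophenyl)-5a,10b-dihydro-4H,6H-indeno[2,1-b][1,2,4]triazolo[4,3-d][1,4]oxazinium tetrafluoroborate (15 mol %), KN(SiMe3)2 (15 mol %), toluene, 23 °C
Reagents that add atoms: none
Why: Asymmetric intramolecular Stetter reaction: the triazolylidene converts the aldehyde into an acyl anion equivalent that adds 6-exo-trig to the enoate β-carbon on the face left open by the aminoindane backbone, which sets C3 (R), while the electron-poor N-C6F5 catalyst and the merely catalytic base are chosen to cope with the hindered aldehyde and to avoid enolisation of the product.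

Step 5
Reactants: 7 methyl 2-[(3R)-5-(tert-butyldimethylsilyloxy)-7-methoxy-4-oxochroman-3-yl]acetate
Product: 9 (3aR,9bR)-9-(tert-butyldimethylsilyloxy)-7-methoxy-3,3a,4,9b-tetrahydro-2H-furo[3,2-c]chromen-2-one (cis-fused lactone), via cis-hydroxy ester 8 (not isolated)
Conditions: LiBH(s-Bu)3, THF, −78 to 0 °C; aq NH4Cl (no oxidative work-up)
Reagents that add atoms: none
Why: Substrate-controlled ketone reduction followed by lactonisation: the bulky borohydride attacks C4 on the face opposite the C3 side chain, so the new C4 oxygen (R) is cis to that chain and, as the lithium alkoxide, closes the γ-lactone with loss of methoxide, the non-oxidative work-up sparing lactone and aryl silyl ether.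

Step 6
Reactants: 9 cis-fused lactone; 10 N,O-dimethylhydroxylamine hydrochloride
Product: 11 2-[(3R,4R)-5-(tert-butyldimethylsilyloxy)-4-hydroxy-7-methoxychroman-3-yl]-N-methoxy-N-methylacetamide
Conditions: 10 (3 equiv), i-PrMgCl (6 equiv), THF, −20 to 0 °C; aq NH4Cl
Reagents that add atoms: N,O-dimethylhydroxylamine hydrochloride, CNOC.Cl
Why: Weinreb amide formation by aminolysis of the lactone with the chloromagnesium amide of N,O-dimethylhydroxylamine, a basic, non-Lewis-acidic reagent that should not ionise the electron-rich benzylic C4–O bond and touches neither stereocentre.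

Step 7
Reactants: 11 hydroxy Weinreb amide; 12 tert-butyldimethylsilyl trifluoromethanesulfonate
Product: 13 2-[(3R,4R)-4,5-bis(tert-butyldimethylsilyloxy)-7-methoxychroman-3-yl]-N-methoxy-N-methylacetamide
Conditions: 12, 2,6-lutidine, CH2Cl2, −78 to 0 °C
Reagents that add atoms: tert-butyldimethylsilyl trifluoromethanesulfonate, CC(C)(C)[Si](C)(C)OS(=O)(=O)C(F)(F)F
Why: Silyl triflate silylation of a hindered secondary alcohol buffered by 2,6-lutidine at low temperature, which should avoid ionisation at C4; a silyl shift from O5 to O4 during step 6 would be harmless, since the free oxygen is silylated here in either case.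

Step 8
Reactants: 14 prenyl bromide (1-bromo-3-methylbut-2-ene); 15 ethynylmagnesium bromide
Product: 16 5-methylhex-4-en-1-yne
Conditions: HC≡CMgBr (3 equiv), CuBr·SMe2 (5 mol %), THF, 0 to 23 °C; distil
Reagents that add atoms: ethynylmagnesium bromide, C#C[Mg]Br
Why: Copper-catalysed coupling of an alkynyl Grignard reagent with an allylic bromide, expected to occur at the unhindered primary carbon (SN2) and not at the gem-dimethyl terminus; excess acetylide suppresses double alkylation.

Step 9
Reactants: 16 5-methylhex-4-en-1-yne; 17 iodine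
Product: 19 (1E)-1-iodo-5-methylhexa-1,4-diene, via alkenylzirconocene chloride 18 (not isolated)
Conditions: Cp2Zr(H)Cl (1.2 equiv), CH2Cl2, 23 °C, dark; then I2, 0 °C
Reagents that add atoms: iodine, II
Why: Hydrozirconation–iodination: syn addition of Zr–H to the terminal alkyne puts zirconium on the terminal carbon and leaves the trisubstituted alkene alone, and iodine cleaves the C–Zr bond with retention to give the E iodide.

Step 10
Reactants: 13 bis-silylated Weinreb amide; 19 (1E)-1-iodo-5-methylhexa-1,4-diene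
Product: 22 (3E)-1-[(3R,4R)-4,5-bis(tert-butyldimethylsilyloxy)-7-methoxychroman-3-yl]-7-methylocta-3,6-dien-2-one, via dienyllithium 20 (not isolated), via tetrahedral lithium adduct 21 (not isolated)
Conditions: 19, t-BuLi (2.0 equiv), Et2O, −78 °C; then 13, THF, −78 to −40 °C; aq NH4Cl
Reagents that add atoms: (1E)-1-iodo-5-methylhexa-1,4-diene, CC(C)=CC/C=C/I
Why: Iodine–lithium exchange with retention of alkene geometry, then acyl substitution on the Weinreb amide, whose chelated tetrahedral adduct 21 survives until the quench and so prevents a second addition.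

Step 11
Reactants: 22 dienone; 23 4-acetamidobenzenesulfonyl azide
Product: 25 (3E)-1-diazo-1-[(3R,4R)-4,5-bis(tert-butyldimethylsilyloxy)-7-methoxychroman-3-yl]-7-methylocta-3,6-dien-2-one, via trifluoroacetyl diketone 24 (not isolated)
Conditions: LiN(SiMe3)2, THF, −78 °C; CF3CO2CH2CF3, −78 °C; aq NH4Cl; then 23, Et3N, H2O (1 equiv), MeCN, 23 °C
Reagents that add atoms: 4-acetamidobenzenesulfonyl azide, CC(=O)Nc1ccc(cc1)S(=O)(=O)N=[N+]=[N-]
Why: Detrifluoroacetylative (Regitz-type) diazo transfer: the lithium amide bound to the carbonyl oxygen removes an α′ proton kinetically (the doubly allylic γ-CH2 lies trans across the E alkene and out of its reach), C-trifluoroacetylation gives 1,3-diketone 24, and the sulfonyl azide with Et3N installs N2 with loss of the trifluoroacetyl group, leaving C3 and C4 untouched.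

Step 12
Reactants: 26 chloroacetaldehyde dimethyl acetal
Product: 29 methoxyacetylene, via 1-chloro-2-methoxyethene 27 (not isolated), via sodium methoxyacetylide 28 (not isolated)
Conditions: NaNH2 (3 equiv), liquid NH3, −33 °C; evaporate NH3; cold aq NaCl; distil into a cold trap, use as a cold solution in ClCH2CH2Cl
Reagents that add atoms: none
Why: Twofold elimination with NaNH2 (methanol, then HCl) gives the sodium acetylide 28, which is protonated on aqueous quench; the volatile ynol ether is distilled and used at once.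

Step 13
Reactants: 25 chroman-3-yl diazo dienone; 29 methoxyacetylene
Product: 34 4-[(3R,4R)-4,5-bis(tert-butyldimethylsilyloxy)-7-methoxychroman-3-yl]-5-methoxy-2-(3-methylbut-2-en-1-yl)phenol, via vinylketene 30 (not isolated), via cyclobutenone 31 (not isolated), via dienylketene 32 (not isolated), via cyclohexadienone 33 (not isolated)
Conditions: 29 (3 equiv), hν (medium-pressure Hg lamp, Pyrex filter), ClCH2CH2Cl, 20 °C; then 80 °C, sealed tube
Reagents that add atoms: methoxyacetylene, COC#C
Why: Irradiation expels N2 from 25 and the alkenyl group shifts from the carbonyl carbon to C1′ (Wolff rearrangement, bond C1′–C6′), giving vinylketene 30 whose carbonyl carbon becomes C4′. Regioselective [2+2] cycloaddition with methoxyacetylene (bonds C3′–C4′ and C1′–C2′) gives cyclobutenone 31; on heating, four-electron electrocyclic opening to dienylketene 32 and six-electron electrocyclic closure (bond C4′–C5′) close ring B, and dienone 33 tautomerises to the phenol. The closest known reaction type is the diazo ketone (second-generation) form of the Danheiser benzannulation with alkoxyacetylenes, which gives resorcinol monoethers. No lasting stereocentre is formed (the sp3 centres of 31 and 33 are lost on aromatisation), and C3 and C4 are spectators under these neutral conditions. The step needs a single alkyne orientation, which the polarity of the ynol ether secures: its unsubstituted, nucleophilic carbon attacks the electrophilic ketene carbonyl carbon, so OMe ends at C2′ next to C1′, OH at C4′ and the prenyl group at C5′. It also needs the Wolff shift to outrun a 1,2-hydride shift from C3–H, which is why direct photolysis is used and not thermal or metal-catalysed loss of N2, and why both hydroxyls are silylated so that nothing in the substrate can trap the ketenes.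

Step 14
Reactants: 34 bis-silylated isoflavan-4-ol
Product: 35 (3R,4R)-3-[4-hydroxy-2-methoxy-5-(3-methylbut-2-en-1-yl)phenyl]-7-methoxychroman-4,5-diol (target, CNP0265409.1)
Conditions: Bu4NF, AcOH (1:1, 3 equiv), THF, 0 to 23 °C; aq NH4Cl
Reagents that add atoms: none
Why: Fluoride-induced cleavage of the aryl and the secondary alkyl silyl ether; buffering with acetic acid keeps the medium near neutral, so neither acid-promoted ionisation at C4 nor base-promoted quinone methide formation should occur and the prenyl alkene is untouched.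

**Compound list**

1 | 2,4,6-trimethoxybenzaldehyde | COc1cc(OC)c(C=O)c(OC)c1 | starting material
2 | 2,6-dihydroxy-4-methoxybenzaldehyde | COc1cc(O)c(C=O)c(O)c1 | intermediate
3 | methyl (2E)-4-bromobut-2-enoate | COC(=O)/C=C/CBr | starting material
4 | methyl (2E)-4-(2-formyl-3-hydroxy-5-methoxyphenoxy)but-2-enoate | COC(=O)/C=C/COc1cc(OC)cc(O)c1C=O | intermediate
5 | tert-butyldimethylsilyl chloride | CC(C)(C)[Si](C)(C)Cl | starting material
6 | methyl (2E)-4-[3-(tert-butyldimethylsilyloxy)-2-formyl-5-methoxyphenoxy]but-2-enoate | COC(=O)/C=C/COc1cc(OC)cc(O[Si](C)(C)C(C)(C)C)c1C=O | intermediate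
7 | methyl 2-[(3R)-5-(tert-butyldimethylsilyloxy)-7-methoxy-4-oxochroman-3-yl]acetate | COc1cc(O[Si](C)(C)C(C)(C)C)c2c(c1)OC[C@@H](CC(=O)OC)C2=O | intermediate
8 | methyl 2-[(3R,4R)-5-(tert-butyldimethylsilyloxy)-4-hydroxy-7-methoxychroman-3-yl]acetate (cis-hydroxy ester, formed as its lithium alkoxide) | COc1cc(O[Si](C)(C)C(C)(C)C)c2c(c1)OC[C@@H](CC(=O)OC)[C@H]2O | intermediate (not isolated)
9 | (3aR,9bR)-9-(tert-butyldimethylsilyloxy)-7-methoxy-3,3a,4,9b-tetrahydro-2H-furo[3,2-c]chromen-2-one | COc1cc(O[Si](C)(C)C(C)(C)C)c2c(c1)OC[C@@H](CC(=O)O3)[C@H]23 | intermediate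
10 | N,O-dimethylhydroxylamine hydrochloride | CNOC.Cl | starting material
11 | 2-[(3R,4R)-5-(tert-butyldimethylsilyloxy)-4-hydroxy-7-methoxychroman-3-yl]-N-methoxy-N-methylacetamide | COc1cc(O[Si](C)(C)C(C)(C)C)c2c(c1)OC[C@@H](CC(=O)N(C)OC)[C@H]2O | intermediate
12 | tert-butyldimethylsilyl trifluoromethanesulfonate | CC(C)(C)[Si](C)(C)OS(=O)(=O)C(F)(F)F | starting material
13 | 2-[(3R,4R)-4,5-bis(tert-butyldimethylsilyloxy)-7-methoxychroman-3-yl]-N-methoxy-N-methylacetamide | COc1cc(O[Si](C)(C)C(C)(C)C)c2c(c1)OC[C@@H](CC(=O)N(C)OC)[C@H]2O[Si](C)(C)C(C)(C)C | intermediate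
14 | prenyl bromide (1-bromo-3-methylbut-2-ene) | CC(C)=CCBr | starting material
15 | ethynylmagnesium bromide | C#C[Mg]Br | starting material
16 | 5-methylhex-4-en-1-yne | CC(C)=CCC#C | intermediate
17 | iodine | II | starting material
18 | chlorobis(cyclopentadienyl)[(1E)-5-methylhexa-1,4-dien-1-yl]zirconium (cyclopentadienyl rings drawn σ-bonded) | CC(C)=CC/C=C/[Zr](Cl)(C1C=CC=C1)C1C=CC=C1 | intermediate (not isolated)
19 | (1E)-1-iodo-5-methylhexa-1,4-diene | CC(C)=CC/C=C/I | intermediate
20 | [(1E)-5-methylhexa-1,4-dien-1-yl]lithium | CC(C)=CC/C=C/[Li] | intermediate (not isolated)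
21 | lithium alkoxide of the tetrahedral adduct of 20 with 13 (hemiaminal carbon unspecified) | COc1cc(O[Si](C)(C)C(C)(C)C)c2c(c1)OC[C@@H](CC(O[Li])(/C=C/CC=C(C)C)N(C)OC)[C@H]2O[Si](C)(C)C(C)(C)C | intermediate (not isolated)
22 | (3E)-1-[(3R,4R)-4,5-bis(tert-butyldimethylsilyloxy)-7-methoxychroman-3-yl]-7-methylocta-3,6-dien-2-one | COc1cc(O[Si](C)(C)C(C)(C)C)c2c(c1)OC[C@@H](CC(=O)/C=C/CC=C(C)C)[C@H]2O[Si](C)(C)C(C)(C)C | intermediate
23 | 4-acetamidobenzenesulfonyl azide | CC(=O)Nc1ccc(cc1)S(=O)(=O)N=[N+]=[N-] | starting material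
24 | (5E)-3-[(3R,4R)-4,5-bis(tert-butyldimethylsilyloxy)-7-methoxychroman-3-yl]-1,1,1-trifluoro-9-methyldeca-5,8-diene-2,4-dione (C3 of the chain unspecified) | COc1cc(O[Si](C)(C)C(C)(C)C)c2c(c1)OC[C@@H](C(C(=O)C(F)(F)F)C(=O)/C=C/CC=C(C)C)[C@H]2O[Si](C)(C)C(C)(C)C | intermediate (not isolated)
25 | (3E)-1-diazo-1-[(3R,4R)-4,5-bis(tert-butyldimethylsilyloxy)-7-methoxychroman-3-yl]-7-methylocta-3,6-dien-2-one | COc1cc(O[Si](C)(C)C(C)(C)C)c2c(c1)OC[C@@H](C(=[N+]=[N-])C(=O)/C=C/CC=C(C)C)[C@H]2O[Si](C)(C)C(C)(C)C | intermediate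
26 | chloroacetaldehyde dimethyl acetal | COC(CCl)OC | starting material
27 | 1-chloro-2-methoxyethene (geometry unspecified) | COC=CCl | intermediate (not isolated)
28 | sodium methoxyacetylide | COC#C[Na] | intermediate (not isolated)
29 | methoxyacetylene | COC#C | intermediate
30 | (3E)-2-[(3R,4R)-4,5-bis(tert-butyldimethylsilyloxy)-7-methoxychroman-3-yl]-7-methylocta-1,3,6-trien-1-one (vinylketene) | COc1cc(O[Si](C)(C)C(C)(C)C)c2c(c1)OC[C@@H](C(=C=O)/C=C/CC=C(C)C)[C@H]2O[Si](C)(C)C(C)(C)C | intermediate (not isolated)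
31 | 4-[(3R,4R)-4,5-bis(tert-butyldimethylsilyloxy)-7-methoxychroman-3-yl]-3-methoxy-4-[(1E)-5-methylhexa-1,4-dien-1-yl]cyclobut-2-en-1-one (C4 of the four-membered ring unspecified) | COc1cc(O[Si](C)(C)C(C)(C)C)c2c(c1)OC[C@@H](C3(/C=C/CC=C(C)C)C(=O)C=C3OC)[C@H]2O[Si](C)(C)C(C)(C)C | intermediate (not isolated)
32 | (3Z,5E)-4-[(3R,4R)-4,5-bis(tert-butyldimethylsilyloxy)-7-methoxychroman-3-yl]-3-methoxy-9-methyldeca-1,3,5,8-tetraen-1-one (dienylketene, alkenyl group cis to the ketenyl group) | COc1cc(O[Si](C)(C)C(C)(C)C)c2c(c1)OC[C@@H](\C(\C=C\CC=C(C)C)=C(\C=C=O)OC)[C@H]2O[Si](C)(C)C(C)(C)C | intermediate (not isolated)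
33 | 4-[(3R,4R)-4,5-bis(tert-butyldimethylsilyloxy)-7-methoxychroman-3-yl]-3-methoxy-6-(3-methylbut-2-en-1-yl)cyclohexa-2,4-dien-1-one (C6 unspecified) | COc1cc(O[Si](C)(C)C(C)(C)C)c2c(c1)OC[C@@H](C3=CC(CC=C(C)C)C(=O)C=C3OC)[C@H]2O[Si](C)(C)C(C)(C)C | intermediate (not isolated)
34 | 4-[(3R,4R)-4,5-bis(tert-butyldimethylsilyloxy)-7-methoxychroman-3-yl]-5-methoxy-2-(3-methylbut-2-en-1-yl)phenol | COc1cc(O[Si](C)(C)C(C)(C)C)c2c(c1)OC[C@@H](c1cc(CC=C(C)C)c(O)cc1OC)[C@H]2O[Si](C)(C)C(C)(C)C | intermediate
35 | (3R,4R)-3-[4-hydroxy-2-methoxy-5-(3-methylbut-2-en-1-yl)phenyl]-7-methoxychroman-4,5-diol | COc1cc(O)c2c(c1)OC[C@@H](c1cc(CC=C(C)C)c(O)cc1OC)[C@H]2O | target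

**Count**

Total steps: 14. Longest linear sequence: 11 (steps 1–7, 10, 11, 13, 14). Steps 8–9 (dienyl iodide) and step 12 (methoxyacetylene) are side branches.

**Three steps most likely to fail**

1. Step 13 (benzannulation). After loss of N2, the hydrogen on C3 may shift to the carbene carbon faster than the alkenyl group migrates, which gives an enone and no vinylketene. The crowded vinylketene may also capture the alkyne too slowly and dimerise or be trapped by the product phenol. The fallback brings ring B in preformed; it sets out from 2 and returns at target 35.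
   - Ring A ketone: monosilylation of 2 (5, Et3N, CH2Cl2, 0 °C) gives 2-(tert-butyldimethylsilyloxy)-6-hydroxy-4-methoxybenzaldehyde F1. CH2=CHMgBr (2.2 equiv, THF, −78 °C) gives allylic alcohol F2, which is oxidised without delay (MnO2, CH2Cl2) to aryl vinyl ketone F3. This closes by 6-endo oxa-Michael addition to 5-(tert-butyldimethylsilyloxy)-7-methoxychroman-4-one F4.
   - Ring B bromide: commercial 4-bromo-3-methoxyphenol F5 is C-prenylated at the free position ortho to OH (NaH, 14, toluene) to 4-bromo-5-methoxy-2-(3-methylbut-2-en-1-yl)phenol F6 and silylated (5, imidazole, DMF) to aryl bromide F7.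
   - Union and stereocentres: palladium-catalysed ketone α-arylation (Pd(OAc)2, t-Bu3P·HBF4, K3PO4, toluene, 80 °C) joins F4 and F7 to racemic isoflavanone F8. Asymmetric transfer hydrogenation under dynamic kinetic resolution (RuCl[(R,R)-TsDPEN](p-cymene), HCO2H/Et3N, 23 °C; catalyst sense expected by analogy with aryl alkyl ketones) should give cis-(3R,4R)-alcohol F9, because C3 of a 3-aryl ketone epimerises readily. Bu4NF/AcOH then gives 35.

2. Step 4 (Stetter cyclisation). The carbene may add too slowly to the doubly ortho-substituted, electron-rich aldehyde, so turnover stalls, or the product may lose enantiopurity by enolisation at C3. The fallback sets the stereocentres by reduction and not by the carbene; it sets out from 6 and returns at 9. Cyclisation with a small achiral thiazolium catalyst under more forcing conditions (3-benzyl-5-(2-hydroxyethyl)-4-methylthiazolium chloride, Et3N, 1,4-dioxane, 70 °C) gives racemic keto ester F10. Asymmetric transfer hydrogenation under dynamic kinetic resolution (RuCl[(R,R)-TsDPEN](p-cymene), HCO2H, DBU, 30 °C) should reduce the (3R) ketone selectively while C3 equilibrates through the enol or by reversible retro-oxa-Michael ring opening. This gives cis-hydroxy ester 8, which lactonises to 9.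

3. Step 11 (diazo transfer). The base may remove a doubly allylic γ-proton in competition with the α′ proton, which moves the skipped diene into conjugation or puts the acyl group on the wrong carbon. The fallback installs the activating group before the dienone exists, so that no strong base meets the skipped dienone; it sets out from 13 and returns at 25.
   - LiN(i-Pr)2 and HCO2Et (THF, −78 °C) formylate the only enolisable position of 13 to α-formyl amide F11.
   - Et3SiCl/Et3N masks it as silyl enol ether F12.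
   - Dienyllithium 20 (from 19 and t-BuLi as in step 10) adds to the amide carbonyl to give β-silyloxy dienone F13.
   - Aqueous Et3N in MeCN unmasks α-formyl ketone F14, and 23 then transfers the diazo group with loss of the formyl group (deformylative Regitz transfer) to give 25.

**Further compounds**

F1 | step 13 | 2-(tert-butyldimethylsilyloxy)-6-hydroxy-4-methoxybenzaldehyde | COc1cc(O)c(C=O)c(O[Si](C)(C)C(C)(C)C)c1
F2 | step 13 | 1-[2-(tert-butyldimethylsilyloxy)-6-hydroxy-4-methoxyphenyl]prop-2-en-1-ol (racemic) | COc1cc(O)c(C(O)C=C)c(O[Si](C)(C)C(C)(C)C)c1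
F3 | step 13 | 1-[2-(tert-butyldimethylsilyloxy)-6-hydroxy-4-methoxyphenyl]prop-2-en-1-one | COc1cc(O)c(C(=O)C=C)c(O[Si](C)(C)C(C)(C)C)c1
F4 | step 13 | 5-(tert-butyldimethylsilyloxy)-7-methoxychroman-4-one | COc1cc(O[Si](C)(C)C(C)(C)C)c2c(c1)OCCC2=O
F5 | step 13 | 4-bromo-3-methoxyphenol (commercial input) | COc1cc(O)ccc1Br
F6 | step 13 | 4-bromo-5-methoxy-2-(3-methylbut-2-en-1-yl)phenol | COc1cc(O)c(CC=C(C)C)cc1Br
F7 | step 13 | [4-bromo-5-methoxy-2-(3-methylbut-2-en-1-yl)phenoxy](tert-butyl)dimethylsilane | COc1cc(O[Si](C)(C)C(C)(C)C)c(CC=C(C)C)cc1Br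
F8 | step 13 | 5-(tert-butyldimethylsilyloxy)-3-[4-(tert-butyldimethylsilyloxy)-2-methoxy-5-(3-methylbut-2-en-1-yl)phenyl]-7-methoxychroman-4-one (racemic) | COc1cc(O[Si](C)(C)C(C)(C)C)c2c(c1)OCC(c1cc(CC=C(C)C)c(O[Si](C)(C)C(C)(C)C)cc1OC)C2=O
F9 | step 13 | (3R,4R)-5-(tert-butyldimethylsilyloxy)-3-[4-(tert-butyldimethylsilyloxy)-2-methoxy-5-(3-methylbut-2-en-1-yl)phenyl]-7-methoxychroman-4-ol | COc1cc(O[Si](C)(C)C(C)(C)C)c2c(c1)OC[C@@H](c1cc(CC=C(C)C)c(O[Si](C)(C)C(C)(C)C)cc1OC)[C@H]2O
F10 | step 4 | methyl 2-[5-(tert-butyldimethylsilyloxy)-7-methoxy-4-oxochroman-3-yl]acetate (racemic) | COc1cc(O[Si](C)(C)C(C)(C)C)c2c(c1)OCC(CC(=O)OC)C2=O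
F11 | step 11 | 2-[(3R,4R)-4,5-bis(tert-butyldimethylsilyloxy)-7-methoxychroman-3-yl]-N-methoxy-N-methyl-3-oxopropanamide (drawn as the aldehyde tautomer) | COc1cc(O[Si](C)(C)C(C)(C)C)c2c(c1)OC[C@@H](C(C=O)C(=O)N(C)OC)[C@H]2O[Si](C)(C)C(C)(C)C
F12 | step 11 | 2-[(3R,4R)-4,5-bis(tert-butyldimethylsilyloxy)-7-methoxychroman-3-yl]-N-methoxy-N-methyl-3-(triethylsilyloxy)prop-2-enamide (geometry unspecified) | COc1cc(O[Si](C)(C)C(C)(C)C)c2c(c1)OC[C@@H](C(=CO[Si](CC)(CC)CC)C(=O)N(C)OC)[C@H]2O[Si](C)(C)C(C)(C)C
F13 | step 11 | (4E)-2-[(3R,4R)-4,5-bis(tert-butyldimethylsilyloxy)-7-methoxychroman-3-yl]-8-methyl-1-(triethylsilyloxy)nona-1,4,7-trien-3-one (enol ether geometry unspecified) | COc1cc(O[Si](C)(C)C(C)(C)C)c2c(c1)OC[C@@H](C(=CO[Si](CC)(CC)CC)C(=O)/C=C/CC=C(C)C)[C@H]2O[Si](C)(C)C(C)(C)C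
F14 | step 11 | (4E)-2-[(3R,4R)-4,5-bis(tert-butyldimethylsilyloxy)-7-methoxychroman-3-yl]-8-methyl-3-oxonona-4,7-dienal (drawn as the aldehyde tautomer) | COc1cc(O[Si](C)(C)C(C)(C)C)c2c(c1)OC[C@@H](C(C=O)C(=O)/C=C/CC=C(C)C)[C@H]2O[Si](C)(C)C(C)(C)C
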